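The number to carry through this flask is a pure ratio: target over isomer of the product, each summed over the 10 earlier readings, which gives 1.08.

| flask | substrate | remark | time |
|---|---|---|---|
| violet | 0.060 M | run made earlier |  |
| grey | 0.090 M | run made earlier |  |
| flask | 0.12 M |  | 15 d |

- violet (time / d: target / %, isomer of the product / %, substrate / %): 2.50: 28, 24, 8; 5.00: 18, 16, 6; 8.00: 9, 12, 5; 10.0: 12, 12, 1; 12.0: 9, 9, 6
- grey (time / d: target / %, isomer of the product / %, substrate / %): 2.50: 20, 20, 9; 5.00: 11, 10, 9; 8.00: 12, 9, 1; 10.0: 7, 8, 4; 12.0: 9, 5, 3

(scatter of a reading: 2 percentage points)



- share of target in target plus isomer of the product at 5.0 min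
- share of target in target plus isomer of the product at 5.0 h
- share of target in target plus isomer of the product at 15 d

The balance of substrate comes first. The three violet readings add up to 60.0% at 2.50 d but 24.0% at 12.0 d, so charge is leaving for something unread. Target and isomer of the product fall together in the violet run meanwhile, which this reckoning reads as thermodynamic control, the two taken to be in equilibrium with each other. As a share, the ratio means 51.9% target.

Is one number enough? Across the violet and grey charges it holds within the readings: violet alone gives 51.0% and grey 53.2%, against a scatter of 2 percentage points on one reading. So this reckoning puts the flask at 51.9% at 15 d. Before the first reading at 2.50 d it is untested, since 5.0 min and 5.0 h come earlier, and this reckoning leaves both open.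

The forecast, unlike this reckoning, commits at the early times too, with 52%, 52% and 52%, while granting that “the early ratio could be kinetic and differ”.

The flask gives 67.6% at 5.0 min, 50.6% at 5.0 h and 50.8% at 15 d.

    target ⇌ isomer of the product (k = 7.60 × 10⁻⁵ /s)
    substrate ⇌ isomer of the product (K = 2.90, k = 8.04 × 10⁻⁴ /s)
    2 substrate → self-condensation product (k = 0.00140 /M/s)
    substrate ⇌ target (K = 3.00, k = 0.00181 /s)

In the flask, target reaches its highest amount at 0.307 h, later than the 5.0 min sample. At 15 d the flask holds 4.14% of isomer of the product, and 1.08 turns that into 4.47% of target, where 4.28% stands. In the neighbour charged with 0.20 M, the isomer of the product at 15 d is 2.59%, and 1.08 turns that into 2.80% of target, where 2.68% stands.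

The readings come from a simulation from invented constants; noise was put on by code.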